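| flask | starting material | free catalyst | time |
|---|---|---|---|
| larch | 0.400 M | 0.0400 M |  |
| cedar | 0.800 M | 0.0400 M |  |
| alder | 0.400 M | 0.120 M |  |
| maple | 1.80 M | 0.0400 M | 53 min |

- larch run (time / min: [target] / M): 8.8: 0.0751; 18: 0.1454; 26: 0.1915; 35: 0.2319; 44: 0.2610; 53: 0.2845
- cedar run (time / min: [target] / M): 8.8: 0.0882; 18: 0.1692; 26: 0.2219; 35: 0.2630; 44: 0.2901; 53: 0.3139
- alder run (time / min: [target] / M): 8.8: 0.3679; 18: 0.3978; 26: 0.4006; 35: 0.3995; 44: 0.3998; 53: 0.3995

(standard deviation of a reading: 0.001 M)

- Overall: starting material -> target, with free catalyst as catalyst.
- Constant volume, constant temperature.
- What is held in complexes is read along with the free species.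
- An order is taken over about fifteen percent of the charge, up and down.

- the exponent of [starting material] in the starting rate at the charge of the larch run (at the point where two percent of the starting material have become target) (one fixed amount of target, the same in the runs compared)
- the exponent of [free catalyst] in the starting rate at the charge of the larch run (at the point where two percent of the starting material have become target)
- target in the maple run at 53 min, as a share of the starting material charged

1. Over time the cedar run slowed. Target rose at 0.00880 M min⁻¹ between its first two readings and at 0.00264 M min⁻¹ between its last two, a fall by a factor of 3.33.

2. Starting material fell by a factor of 1.35 over that span, a smaller factor. So I read a fading catalyst.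

3. I used two times. The fade time is the time in which the rate falls by a factor of e, and the cedar readings gave 29.2 min. The turn time is the charge of starting material divided by the first slope.

4. Their ratio, fade time over turn time, times the charge gave my carried quantity. The reach is the first slope times the fade time, the target a charge of catalyst makes before it fades. The cedar first slope of 0.0100 M min⁻¹ gave 0.292 M.

5. The alder turn time was 9.57 min, shorter than the cedar fade time. I assumed the alder catalyst faded no faster. That run ended at 0.3995 M from 0.400 M charged, so starting material was the limiting reagent there.

6. Doubling the charge raised the first slope by a factor of 1.17, so I kept the cedar slope for the maple run. Its turn time was 180 min, far longer than the fade time. My share was therefore 16.2%.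

7. The forecast gave 0.3, 2.3 and 16%, by its own route, with this ground: “So product inhibition or catalyst loss dominates late.”

8. The flask gave these results.

    active catalyst + starting material ⇌ catalyst-substrate complex, settled at all times (0.9970 L mol⁻¹)
    catalyst-substrate complex + active catalyst → target + 2 active catalyst (38.28 L mol⁻¹ min⁻¹)
    active catalyst + starting material → spent catalyst + starting material (0.04908 L mol⁻¹ min⁻¹)
    free catalyst → active catalyst (0.8760 min⁻¹)

The orders came out at 0.29 and 1.3, the second against the forecast's 2.3. The maple run gave 11.9%, which is 0.215 M of target, less than the reach of 0.292 M. With the cedar slope held, that share means a fade time of 21.4 min, shorter than the cedar reading. In the alder run, half of the charge had turned by 3.92 min, against the cedar fade time of 29.2 min.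

All runs are simulated for an exercise; the scatter is artificial.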